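## Analysis of the target

- The target is a flavone: ring A (benzo ring, C4a–C8a), ring C (pyranone, O1–C4) and ring B (the phenyl group on C2) form the chrysin skeleton with hydroxyls on C5 and C7. C6 carries a 1-methylpiperidin-2-yl group bonded through C2' (primed atoms belong to the piperidine).
- C2' is the only stereocentre. From the SMILES it is (R), with priorities N1' > C6 > C3' > H. It is benzylic, bonded to nitrogen, and lies between the two ortho oxygens O5 and O7.
- Three features are sensitive. The ortho-hydroxybenzylic amine can ionise at C2'–N1' under hot acid or base, and ring opening and reclosure of that kind would racemise C2'. A 6-substituted 5,7-dihydroxyflavone can isomerise to the 8-substituted one by opening and reclosing ring C in hot mineral acid (Wessely–Moser rearrangement). The free C8–H position of the dihydroxyflavone is nucleophilic towards iminium ions and aldehydes.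
- The difficulty is ring A. It is hexasubstituted, and the bond C6–C2' joins a stereogenic sp3 carbon to an arene position flanked by two oxygens. Making that bond on a preformed phloroglucinol with control of absolute configuration is hard. So is telling C6 from C8, which means telling O1 from O5 and O7.
- The strategy rests on one structural fact. C6 together with C2', N1' and the chain C3'–C6' is the skeleton of pipecolic acid, with C2' as the α-carbon and C6 as the carboxyl carbon. (R)-Pipecolic acid 1 therefore supplies the stereocentre and the first atom of ring A, and the other five ring A carbons can be grown around that atom.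
- O1 is the ring A oxygen para to C6. On a ring that is symmetric about the C6–C8a axis it can be told apart from O5 and O7 by position alone.

## Retrosynthetic reasoning

**26 to 25 (O–Si bonds).** The two phenols are uncovered last from the bis-silyl ether 25. While they are silylated, ring A is less nucleophilic and C2' cannot ionise through a phenoxide. The final step then only has to cleave two aryl silyl ethers at or below room temperature.

**25 to 23 (N1'–CH3).** The N-methyl group is traced to the tert-butyl carbamate of 23 by way of the secondary ammonium salt 24. A carbamate nitrogen is needed through the whole route: a basic amine would add to ketenes in the key step and would complicate iodination and palladium catalysis. Methylation is placed before desilylation so that the one-carbon electrophile never meets a free 5,7-dihydroxyflavone.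

**23 to 19 and 20 (C4a–C4, C4–C3 and O1–C2).** Ring C is cut into the ortho-iodophenol 19, phenylacetylene 20 and one carbonyl carbon delivered by carbonylative coupling. The sequence passes through ynone 21 and enaminone 22. The cut is made here because the only free hydroxyl of 19 is the one para to C6. With O5 and O7 silylated, only that oxygen can close the pyranone, so the 6-substituted flavone must form and the 8-substituted isomer cannot.

**19 to 18 to 17 to 16 (C4a–I, O1–benzyl, O5–Si).** The iodine goes in ortho to the free phenol of 18. Both ortho positions of 18 are constitutionally equivalent, since they exchange on rotation about the C6–C2' bond, so the iodination has no regiochemical question. Phenol 18 comes from benzyl ether 17 by hydrogenolysis. Compound 17 comes from 16 by silylating its one free hydroxyl, which is what makes ring A symmetric and blocks O5.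

**16 to 8 and 11 (C5–C6, C7–C8 and C5–C4a).** This is the central disconnection. Ring A is taken apart into the two alkyne carbons of siloxyalkyne 8 (C6 and C7) and the four carbons of cyclobutenone 11 (C5, C8, C8a and C4a). The forward reaction is a thermal cascade through 12, 13, 14 and 15. It places C6 between a hydroxyl and a siloxy group and puts the benzyl ether para to it. The aryl–C2' bond is never made on an arene: it is already present as the propargylic bond of 8.

**8 to 5 to 3 to 2 to 1.** The siloxyalkyne comes from terminal alkyne 5 by oxidising its lithium acetylide 6 to ynolate 7 and silylating on oxygen. Alkyne 5 comes from methyl ester 3 by partial reduction to aldehyde 4 and one-carbon homologation in the same flask, so the epimerisable aldehyde is never stored. Ester 3 comes from 1 through the carbamate acid 2.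

**11 to 9 and 10.** The benzyl vinylogous ester 11 is reached by alkoxy exchange between the commercial ethyl compound 9 and benzyl alcohol 10. Benzyl is chosen because it can be removed later by hydrogenolysis in the presence of silyl ethers and the carbamate.

## Alternatives that were turned down

**Alternative 1: ring C closed by intramolecular O-arylation.**
- Disconnection: O1–C8a. The dimethyl ether A1 of the target is traced to the ortho-bromoaryl 1,3-diketone A2.
- Forward key step: the enol oxygen of A2 displaces the bromide under monovalent copper catalysis (Ullmann-type C–O coupling) to give A1.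
- For: the bromine fixes where O1 goes. There is no 6- versus 8-isomer question, no five-membered aurone closure and no pressurised gas.
- Against: A2 already contains the complete hexasubstituted ring A with C2' in place, so the plan begins after the hard part. Building that arene needs an enantioselective aryl–C2' bond between two methoxy groups and regiocontrolled bromination and acylation. Two methyl ethers must be cleaved at the end with strong Lewis or Brønsted acids at elevated temperature, which are the conditions under which ring C can reopen and C2'–N1' can ionise.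
- Comparison: this alternative is stronger on the pyranone closure. The chosen route offers in its place a stereocentre taken from the chiral pool, a ring A built around it, and oxygen protecting groups that leave at 0 °C.

**Alternative 2: piperidine ring by catalytic asymmetric aza-Diels–Alder reaction.**
- Disconnection: C2'–C3' and N1'–C6'.
- Forward key step: N-aryl aldimine A4 and siloxydiene A5 combine under a chiral BINOL-derived phosphoric acid by Mannich addition and ring closure to give dihydropyridinone A3.
- For: the stereocentre is made catalytically, either enantiomer is available by choice of catalyst, and the arene comes from a simple phloroglucinol aldehyde.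
- Against: the imine carbon of A4 lies between two ortho methoxy groups on a strongly donor-substituted ring. It is a poor, twisted electrophile, outside the range where such catalysts are expected to give high selectivity. After A3 the C5'=C6' bond must be saturated, the C4' carbonyl deleted, and the N-(4-methoxyphenyl) group removed oxidatively in the presence of a more electron-rich arene. N-methylation, the whole of ring C and cleavage of two methyl ethers still follow.
- Comparison: it is stronger in not depending on a chiral-pool acid. The chosen route offers a stereocentre of assured configuration, no redox corrections on the piperidine and fewer steps.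

**Alternative 3: piperidine ring by ring-closing metathesis.**
- Disconnection: C4'=C5'.
- Forward key step: the N-allyl and C-allyl groups of amine A7, as its ammonium salt, are joined by the second-generation Grubbs catalyst (H2IMes)(PCy3)Cl2Ru=CHPh to give tetrahydropyridine A6.
- For: six-membered ring closure by metathesis is among the most predictable ring-forming reactions. The N-methyl group is already in place, and one later hydrogenation would saturate the alkene and remove the benzyl ether together.
- Against: C2' has to be set beforehand, most plausibly by auxiliary-controlled allylation of an imine of the same doubly ortho-substituted benzaldehyde. That adds attachment and removal of the auxiliary and two N-alkylations. The basic nitrogen must be masked as a salt for the ruthenium carbene, and the methyl ethers again demand a harsh final deprotection.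
- Comparison: its ring-forming event is as reliable as, or more reliable than, the thermal cascade chosen here. The chosen strategy accepts a riskier key step and offers in return a shorter path to the stereocentre and protecting groups matched to the sensitivity of the final product.

Key step: step 6

Remarks on the chemistry:
- Flavone numbering (O1, C2–C8a) and primed piperidine numbering are used for all ring A intermediates.
- The ring sp3 carbon of 13 forms as a mixture of epimers and is left undefined in its SMILES. It becomes sp2 in 14, so this has no consequence.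
- Compounds 1, 9, 10 and 20 and all reagents are taken as commercial.

## Route

Step 1
Reactants: 1 (R)-piperidine-2-carboxylic acid
Product: 2 (R)-1-(tert-butoxycarbonyl)piperidine-2-carboxylic acid
Conditions: Boc2O, Et3N, 1,4-dioxane/H2O, 0 °C to rt; then aq. KHSO4
Reagents that add atoms: di-tert-butyl dicarbonate, CC(C)(C)OC(=O)OC(=O)OC(C)(C)C
Why: N-acylation of the secondary amine by the dicarbonate (carbamate formation); C2' is not involved.

Step 2
Reactants: 2 (R)-1-(tert-butoxycarbonyl)piperidine-2-carboxylic acid
Product: 3 1-tert-butyl 2-methyl (R)-piperidine-1,2-dicarboxylate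
Conditions: MeI, K2CO3, DMF, rt
Reagents that add atoms: iodomethane, CI
Why: SN2 O-alkylation of the carboxylate; carbonate is too weak a base to enolise the carbamate-protected amino ester, so C2' should be retained.

Step 3
Reactants: 3 1-tert-butyl 2-methyl (R)-piperidine-1,2-dicarboxylate
Product: 5 tert-butyl (R)-2-ethynylpiperidine-1-carboxylate, via aldehyde 4 (not isolated)
Conditions: i-Bu2AlH, CH2Cl2, −78 °C; then MeOH, K2CO3, Ohira–Bestmann reagent, −78 °C to rt
Reagents that add atoms: dimethyl (1-diazo-2-oxopropyl)phosphonate, COP(=O)(OC)C(=[N+]=[N-])C(C)=O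
Why: Hydride reduction at −78 °C stops at the aluminium hemiacetal, which releases aldehyde 4 when methanol is added; Seyferth–Gilbert homologation in its Ohira–Bestmann form (olefination to a diazoalkene, loss of N2, 1,2-hydrogen shift of the alkylidene carbene) then gives the alkyne in the same flask. Keeping 4 cold and in solution limits epimerisation at C2'.

Step 4
Reactants: 5 tert-butyl (R)-2-ethynylpiperidine-1-carboxylate
Product: 8 tert-butyl (R)-2-[(triisopropylsilyloxy)ethynyl]piperidine-1-carboxylate, via lithium acetylide 6 (not isolated), via lithium ynolate 7 (not isolated)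
Conditions: n-BuLi (1.0 equiv), THF, −78 °C; LiOOt-Bu (from t-BuOOH and LiN(SiMe3)2), −78 to 0 °C; TIPSOTf, −78 to 0 °C
Reagents that add atoms: tert-butyl hydroperoxide, CC(C)(C)OO; triisopropylsilyl trifluoromethanesulfonate, CC(C)[Si](OS(=O)(=O)C(F)(F)F)(C(C)C)C(C)C
Why: Electrophilic oxygen transfer from the lithium peroxide to the acetylide carbon, with tert-butoxide as leaving group, gives ynolate 7, and the bulky silyl triflate traps it on oxygen (the known acetylide-oxidation route to siloxyalkynes). The terminal C–H is far more acidic than C2'–H, so one equivalent of base leaves the stereocentre alone.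

Step 5
Reactants: 9 3-ethoxycyclobut-2-en-1-one; 10 benzyl alcohol
Product: 11 3-(benzyloxy)cyclobut-2-en-1-one
Conditions: 10 (5 equiv), pyridinium p-toluenesulfonate (5 mol%), toluene, 25 °C, 50 mbar (EtOH removed)
Reagents that add atoms: none
Why: Acid-catalysed alkoxy exchange of a vinylogous ester by addition–elimination at C3, as known for 3-alkoxycycloalkenones and squarate esters, driven by excess 10 and removal of ethanol. Room temperature keeps the cyclobutenone below the threshold of its electrocyclic opening.

Step 6
Reactants: 8 tert-butyl (R)-2-[(triisopropylsilyloxy)ethynyl]piperidine-1-carboxylate; 11 3-(benzyloxy)cyclobut-2-en-1-one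
Product: 16 tert-butyl (R)-2-[4-(benzyloxy)-2-hydroxy-6-(triisopropylsilyloxy)phenyl]piperidine-1-carboxylate, via vinylketene 12 (not isolated), via vinylcyclobutenone 13 (not isolated), via dienylketene 14 (not isolated), via cyclohexadienone 15 (not isolated)
Conditions: toluene, 80 to 110 °C, argon, 11 (1.3 equiv) added slowly
Reagents that add atoms: none
Why: This is a Danheiser benzannulation of a cyclobutenone with a trialkylsiloxyalkyne, a known pericyclic cascade. Heating opens 11 by 4π conrotatory cleavage of its C1–C4 bond to vinylketene 12. The ketene C=C of 12 and the alkyne of 8 then undergo [2+2] cycloaddition in which the nucleophilic alkyne carbon (β to the siloxy oxygen, the one bearing C2') bonds to the electrophilic ketene carbon, giving 13 and with it bonds C5–C6 and C7–C8. Compound 13 opens reversibly by a second 4π step to dienylketene 14, and the isomer with the vinyl group cis to the ketene is drained off. Ring A closes by thermal 6π disrotatory electrocyclisation between the ketene carbon and the terminal CH2 (bond C5–C4a), and cyclohexadienone 15 tautomerises irreversibly to phenol 16. No stereocentre is created; C2' is a spectator next to sp or sp2 carbon under neutral aprotic conditions and has no pathway to epimerise. The only selectivity needed is regiochemical, and the matched polarity of ketene and ynol ether secures it: C6 ends between the new hydroxyl and the siloxy group, with the benzyl ether para to it. Slow addition of 11 keeps 12 dilute and limits ketene dimerisation and acylation of the product phenol.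

Step 7
Reactants: 16 tert-butyl (R)-2-[4-(benzyloxy)-2-hydroxy-6-(triisopropylsilyloxy)phenyl]piperidine-1-carboxylate
Product: 17 tert-butyl (R)-2-[4-(benzyloxy)-2,6-bis(triisopropylsilyloxy)phenyl]piperidine-1-carboxylate
Conditions: TIPSCl, imidazole, DMAP (cat.), DMF, 50 °C
Reagents that add atoms: chlorotriisopropylsilane, CC(C)[Si](Cl)(C(C)C)C(C)C
Why: O-silylation of the phenol through the N-silylimidazolium; the chloride is used instead of the triflate so that the carbamate is not attacked. It blocks O5, so that only O1 can later close ring C, and it makes ring A symmetric.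

Step 8
Reactants: 17 tert-butyl (R)-2-[4-(benzyloxy)-2,6-bis(triisopropylsilyloxy)phenyl]piperidine-1-carboxylate
Product: 18 tert-butyl (R)-2-[4-hydroxy-2,6-bis(triisopropylsilyloxy)phenyl]piperidine-1-carboxylate
Conditions: H2 (1 atm), Pd/C (10 wt%), EtOAc, rt
Reagents that add atoms: none
Why: Hydrogenolysis of the unhindered aryl benzyl ether. The benzylic C2'–N1' bond is a carbamate C–N bond shielded by two bulky siloxy groups and should not cleave at 1 atm and room temperature.

Step 9
Reactants: 18 tert-butyl (R)-2-[4-hydroxy-2,6-bis(triisopropylsilyloxy)phenyl]piperidine-1-carboxylate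
Product: 19 tert-butyl (R)-2-[4-hydroxy-3-iodo-2,6-bis(triisopropylsilyloxy)phenyl]piperidine-1-carboxylate
Conditions: N-iodosuccinimide (1.0 equiv), CH2Cl2, −20 to 0 °C, dark
Reagents that add atoms: N-iodosuccinimide, O=C1CCC(=O)N1I
Why: Electrophilic aromatic iodination ortho to the free phenol. The para position is blocked by C2' and the two ortho positions are constitutionally equivalent, so one monoiodide is expected; one equivalent at low temperature limits a second iodination.

Step 10
Reactants: 19 tert-butyl (R)-2-[4-hydroxy-3-iodo-2,6-bis(triisopropylsilyloxy)phenyl]piperidine-1-carboxylate; 20 phenylacetylene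
Product: 23 tert-butyl (R)-2-[4-oxo-2-phenyl-5,7-bis(triisopropylsilyloxy)-4H-chromen-6-yl]piperidine-1-carboxylate, via ynone 21 (not isolated), via enaminone 22 (not isolated)
Conditions: PdCl2(PPh3)2 (5 mol%), CO (20 bar), Et2NH, 100 °C
Reagents that add atoms: carbon monoxide, [C-]#[O+]
Why: Carbonylative Sonogashira-type coupling and annulation of an ortho-iodophenol: oxidative addition to zerovalent palladium, CO insertion and amine-assisted alkynyl transfer give ynone 21. Diethylamine adds to 21 to give enaminone 22, and the phenol displaces the amine by addition–elimination, which directs closure to the six-membered pyranone and away from the aurone. Only O1 is free, so the 6-substituted flavone is the sole possible regioisomer.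

Step 11
Reactants: 23 tert-butyl (R)-2-[4-oxo-2-phenyl-5,7-bis(triisopropylsilyloxy)-4H-chromen-6-yl]piperidine-1-carboxylate
Product: 25 (R)-6-(1-methylpiperidin-2-yl)-2-phenyl-5,7-bis(triisopropylsilyloxy)-4H-chromen-4-one, via piperidinium trifluoroacetate 24 (not isolated)
Conditions: CF3CO2H, CH2Cl2, 0 °C; evaporate; then aq. HCHO, NaBH(OAc)3, i-Pr2NEt, ClCH2CH2Cl, rt
Reagents that add atoms: formaldehyde, C=O
Why: Acidolysis of the carbamate (loss of isobutene and CO2) followed by reductive amination, in which the N-methyleneiminium ion is reduced by the acetoxyborohydride. The chromone carbonyl is a vinylogous ester and is not reduced, and the silylated ring A cannot react with formaldehyde at C8.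

Step 12
Reactants: 25 (R)-6-(1-methylpiperidin-2-yl)-2-phenyl-5,7-bis(triisopropylsilyloxy)-4H-chromen-4-one
Product: 26 (R)-5,7-dihydroxy-6-(1-methylpiperidin-2-yl)-2-phenyl-4H-chromen-4-one
Conditions: n-Bu4NF, AcOH, THF, 0 °C to rt
Reagents that add atoms: none
Why: Fluoride cleavage of the two aryl silyl ethers, driven by Si–F bond formation. Acetic acid buffering keeps the medium near neutral, so neither Wessely–Moser isomerisation nor ionisation at C2' should occur.

## Compound list

1 | (R)-piperidine-2-carboxylic acid | N1CCCC[C@@H]1C(=O)O | starting material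
2 | (R)-1-(tert-butoxycarbonyl)piperidine-2-carboxylic acid | CC(C)(C)OC(=O)N1CCCC[C@@H]1C(=O)O | intermediate
3 | 1-tert-butyl 2-methyl (R)-piperidine-1,2-dicarboxylate | CC(C)(C)OC(=O)N1CCCC[C@@H]1C(=O)OC | intermediate
4 | tert-butyl (R)-2-formylpiperidine-1-carboxylate | CC(C)(C)OC(=O)N1CCCC[C@@H]1C=O | intermediate
5 | tert-butyl (R)-2-ethynylpiperidine-1-carboxylate | CC(C)(C)OC(=O)N1CCCC[C@@H]1C#C | intermediate
6 | lithium 2-[(2R)-1-(tert-butoxycarbonyl)piperidin-2-yl]ethynide | CC(C)(C)OC(=O)N1CCCC[C@@H]1C#[C-].[Li+] | intermediate
7 | lithium 2-[(2R)-1-(tert-butoxycarbonyl)piperidin-2-yl]ethynolate | CC(C)(C)OC(=O)N1CCCC[C@@H]1C#C[O-].[Li+] | intermediate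
8 | tert-butyl (R)-2-[(triisopropylsilyloxy)ethynyl]piperidine-1-carboxylate | CC(C)(C)OC(=O)N1CCCC[C@@H]1C#CO[Si](C(C)C)(C(C)C)C(C)C | intermediate
9 | 3-ethoxycyclobut-2-en-1-one | CCOC1=CC(=O)C1 | starting material
10 | benzyl alcohol | OCc1ccccc1 | starting material
11 | 3-(benzyloxy)cyclobut-2-en-1-one | O=C1CC(OCc2ccccc2)=C1 | intermediate
12 | 3-(benzyloxy)buta-1,3-dien-1-one | C=C(OCc1ccccc1)C=C=O | intermediate
13 | tert-butyl (2R)-2-[3-(1-(benzyloxy)ethenyl)-4-oxo-2-(triisopropylsilyloxy)cyclobut-1-en-1-yl]piperidine-1-carboxylate | CC(C)(C)OC(=O)N1CCCC[C@@H]1C1=C(O[Si](C(C)C)(C(C)C)C(C)C)C(C(=C)OCc2ccccc2)C1=O | intermediate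
14 | tert-butyl (2R)-2-[(3E)-5-(benzyloxy)-1-oxo-3-(triisopropylsilyloxy)hexa-1,3,5-trien-2-yl]piperidine-1-carboxylate | CC(C)(C)OC(=O)N1CCCC[C@@H]1C(=C=O)/C(O[Si](C(C)C)(C(C)C)C(C)C)=C\C(=C)OCc1ccccc1 | intermediate
15 | tert-butyl (2R)-2-[4-(benzyloxy)-6-oxo-2-(triisopropylsilyloxy)cyclohexa-1,3-dien-1-yl]piperidine-1-carboxylate | CC(C)(C)OC(=O)N1CCCC[C@@H]1C1=C(O[Si](C(C)C)(C(C)C)C(C)C)C=C(OCc2ccccc2)CC1=O | intermediate
16 | tert-butyl (R)-2-[4-(benzyloxy)-2-hydroxy-6-(triisopropylsilyloxy)phenyl]piperidine-1-carboxylate | CC(C)(C)OC(=O)N1CCCC[C@@H]1c1c(O)cc(OCc2ccccc2)cc1O[Si](C(C)C)(C(C)C)C(C)C | intermediate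
17 | tert-butyl (R)-2-[4-(benzyloxy)-2,6-bis(triisopropylsilyloxy)phenyl]piperidine-1-carboxylate | CC(C)(C)OC(=O)N1CCCC[C@@H]1c1c(O[Si](C(C)C)(C(C)C)C(C)C)cc(OCc2ccccc2)cc1O[Si](C(C)C)(C(C)C)C(C)C | intermediate
18 | tert-butyl (R)-2-[4-hydroxy-2,6-bis(triisopropylsilyloxy)phenyl]piperidine-1-carboxylate | CC(C)(C)OC(=O)N1CCCC[C@@H]1c1c(O[Si](C(C)C)(C(C)C)C(C)C)cc(O)cc1O[Si](C(C)C)(C(C)C)C(C)C | intermediate
19 | tert-butyl (R)-2-[4-hydroxy-3-iodo-2,6-bis(triisopropylsilyloxy)phenyl]piperidine-1-carboxylate | CC(C)(C)OC(=O)N1CCCC[C@@H]1c1c(O[Si](C(C)C)(C(C)C)C(C)C)cc(O)c(I)c1O[Si](C(C)C)(C(C)C)C(C)C | intermediate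
20 | phenylacetylene | C#Cc1ccccc1 | starting material
21 | tert-butyl (R)-2-[4-hydroxy-3-(3-phenylprop-2-ynoyl)-2,6-bis(triisopropylsilyloxy)phenyl]piperidine-1-carboxylate | CC(C)(C)OC(=O)N1CCCC[C@@H]1c1c(O[Si](C(C)C)(C(C)C)C(C)C)cc(O)c(C(=O)C#Cc2ccccc2)c1O[Si](C(C)C)(C(C)C)C(C)C | intermediate
22 | tert-butyl (R)-2-{3-[(E)-3-(diethylamino)-3-phenylprop-2-enoyl]-4-hydroxy-2,6-bis(triisopropylsilyloxy)phenyl}piperidine-1-carboxylate | CC(C)(C)OC(=O)N1CCCC[C@@H]1c1c(O[Si](C(C)C)(C(C)C)C(C)C)cc(O)c(C(=O)/C=C(/N(CC)CC)c2ccccc2)c1O[Si](C(C)C)(C(C)C)C(C)C | intermediate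
23 | tert-butyl (R)-2-[4-oxo-2-phenyl-5,7-bis(triisopropylsilyloxy)-4H-chromen-6-yl]piperidine-1-carboxylate | CC(C)(C)OC(=O)N1CCCC[C@@H]1c1c(O[Si](C(C)C)(C(C)C)C(C)C)cc2oc(-c3ccccc3)cc(=O)c2c1O[Si](C(C)C)(C(C)C)C(C)C | intermediate
24 | (R)-2-[4-oxo-2-phenyl-5,7-bis(triisopropylsilyloxy)-4H-chromen-6-yl]piperidinium trifluoroacetate | [NH2+]1CCCC[C@@H]1c1c(O[Si](C(C)C)(C(C)C)C(C)C)cc2oc(-c3ccccc3)cc(=O)c2c1O[Si](C(C)C)(C(C)C)C(C)C.[O-]C(=O)C(F)(F)F | intermediate
25 | (R)-6-(1-methylpiperidin-2-yl)-2-phenyl-5,7-bis(triisopropylsilyloxy)-4H-chromen-4-one | CN1CCCC[C@@H]1c1c(O[Si](C(C)C)(C(C)C)C(C)C)cc2oc(-c3ccccc3)cc(=O)c2c1O[Si](C(C)C)(C(C)C)C(C)C | intermediate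
26 | (R)-5,7-dihydroxy-6-(1-methylpiperidin-2-yl)-2-phenyl-4H-chromen-4-one | CN1CCCC[C@@H]1c1c(O)cc2oc(-c3ccccc3)cc(=O)c2c1O | target

## Step count and least certain steps

Total step count: 12. Longest linear sequence: 11 steps (steps 1–4 and 6–12, from 1). Step 5 is a one-step side branch.

**Step 6 (key step).**
- What may go wrong: the electrocyclic opening of 11 may be reluctant, because its vinylogous-ester stabilisation is lost on opening. Vinylketene 12 may dimerise. The [2+2] addition at the branched alkyne carbon may be slow. The product phenol may be acylated by excess ketene. The ketene of 14 may be captured intramolecularly by the carbamate carbonyl before the 6π closure.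
- Fallback, from 10 and 8, rejoining at 12 and then 16: vinylketene 12 is generated without a cyclobutenone. Benzyl alcohol 10 is added to ethyl but-2-ynoate under n-Bu3P catalysis to give ethyl (E)-3-(benzyloxy)but-2-enoate F1. Saponification with LiOH gives (E)-3-(benzyloxy)but-2-enoic acid F2. 1-Chloro-N,N,2-trimethylprop-1-en-1-amine converts F2 under neutral conditions into (E)-3-(benzyloxy)but-2-enoyl chloride F3. Slow addition of Et3N to F3 and 8 in toluene at 25 °C should give 12 by 1,4-dehydrochlorination. Adduct 13 can then form at room temperature, and warming to 80 °C completes the cascade to 16.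

**Step 3.**
- What may go wrong: partial epimerisation of aldehyde 4 in methanolic carbonate, or over-reduction of the ester to the alcohol.
- Fallback, from 3, rejoining at 6: 3 is reduced with i-Bu2AlH at −78 °C and 4 is isolated. Base-free dibromo-olefination (CBr4, PPh3, CH2Cl2, 0 °C; first half of the Corey–Fuchs sequence) gives tert-butyl (R)-2-(2,2-dibromoethenyl)piperidine-1-carboxylate F4. n-BuLi (2.1 equiv) in THF at −78 °C converts F4 directly into lithium acetylide 6, which is oxidised and silylated as in step 4.

**Step 4.**
- What may go wrong: incomplete oxygen transfer to the hindered acetylide, silylation of the ynolate on carbon to a silylketene, or hydrolysis of the siloxyalkyne during isolation.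
- Fallback, from 3, rejoining at 7: Kowalski homologation conditions. LiCHBr2 (from CH2Br2 and lithium 2,2,6,6-tetramethylpiperidide) adds to ester 3 at −78 °C and gives, after loss of methoxide, tert-butyl (R)-2-(2,2-dibromoacetyl)piperidine-1-carboxylate F5 as its lithium enolate. Bromine–lithium exchange with n-BuLi and warming triggers the rearrangement to ynolate 7, which is trapped with TIPSOTf to give 8.

**Step 5.**
- What may go wrong: incomplete exchange, or cleavage of the strained ring by addition of the alcohol to the carbonyl group.
- Fallback, from 9, rejoining at 11: dilute aqueous HCl at room temperature hydrolyses 9 to cyclobutane-1,3-dione F6. This strongly acidic enol is O-benzylated with 10 under Mitsunobu conditions (PPh3, diisopropyl azodicarboxylate, THF, 0 °C) to give 11.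

**Step 9.**
- What may go wrong: a second iodination, or oxidation of the very electron-rich phenol.
- Fallback, from 18, rejoining at 21 and then 23: magnesium-mediated ortho-formylation (MgCl2, Et3N, paraformaldehyde, MeCN, 80 °C) gives tert-butyl (R)-2-[3-formyl-4-hydroxy-2,6-bis(triisopropylsilyloxy)phenyl]piperidine-1-carboxylate F7. Lithium phenylacetylide (from 20 and n-BuLi, 2.2 equiv, THF, −78 °C) adds to give tert-butyl (2R)-2-[4-hydroxy-3-(1-hydroxy-3-phenylprop-2-yn-1-yl)-2,6-bis(triisopropylsilyloxy)phenyl]piperidine-1-carboxylate F8 as a mixture of carbinol epimers. MnO2 in CH2Cl2 oxidises F8 to ynone 21, which is closed to 23 with Et2NH in EtOH at room temperature. This bypasses the iodide altogether.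

**Step 10.**
- What may go wrong: slow oxidative addition of the electron-rich, doubly ortho-substituted iodide. Coupling without CO insertion, leading to a benzofuran. Five-membered closure to the aurone. Aminocarbonylation by diethylamine. Loss of the silyl group on O5 before ring closure, which would let O5 compete and give the 8-substituted isomer.
- Fallback, from 19, rejoining at 21 and then 23: MeMgCl (1.0 equiv) deprotonates the phenol, and i-PrMgCl·LiCl (THF, −20 to 0 °C) then effects iodine–magnesium exchange to give chloromagnesium 4-[(2R)-1-(tert-butoxycarbonyl)piperidin-2-yl]-2-(chloromagnesio)-3,5-bis(triisopropylsilyloxy)phenolate F9. Acylation of F9 with N-methoxy-N-methyl-3-phenylprop-2-ynamide gives ynone 21 after aqueous NH4Cl, and Et2NH in EtOH closes it to 23 without palladium or pressurised gas.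

## Further compounds

F1 | step 6 | ethyl (E)-3-(benzyloxy)but-2-enoate | CCOC(=O)/C=C(\C)OCc1ccccc1
F2 | step 6 | (E)-3-(benzyloxy)but-2-enoic acid | OC(=O)/C=C(\C)OCc1ccccc1
F3 | step 6 | (E)-3-(benzyloxy)but-2-enoyl chloride | ClC(=O)/C=C(\C)OCc1ccccc1
F4 | step 3 | tert-butyl (R)-2-(2,2-dibromoethenyl)piperidine-1-carboxylate | CC(C)(C)OC(=O)N1CCCC[C@@H]1C=C(Br)Br
F5 | step 4 | tert-butyl (R)-2-(2,2-dibromoacetyl)piperidine-1-carboxylate | CC(C)(C)OC(=O)N1CCCC[C@@H]1C(=O)C(Br)Br
F6 | step 5 | cyclobutane-1,3-dione | O=C1CC(=O)C1
F7 | step 9 | tert-butyl (R)-2-[3-formyl-4-hydroxy-2,6-bis(triisopropylsilyloxy)phenyl]piperidine-1-carboxylate | CC(C)(C)OC(=O)N1CCCC[C@@H]1c1c(O[Si](C(C)C)(C(C)C)C(C)C)cc(O)c(C=O)c1O[Si](C(C)C)(C(C)C)C(C)C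
F8 | step 9 | tert-butyl (2R)-2-[4-hydroxy-3-(1-hydroxy-3-phenylprop-2-yn-1-yl)-2,6-bis(triisopropylsilyloxy)phenyl]piperidine-1-carboxylate | CC(C)(C)OC(=O)N1CCCC[C@@H]1c1c(O[Si](C(C)C)(C(C)C)C(C)C)cc(O)c(C(O)C#Cc2ccccc2)c1O[Si](C(C)C)(C(C)C)C(C)C
F9 | step 10 | chloromagnesium 4-[(2R)-1-(tert-butoxycarbonyl)piperidin-2-yl]-2-(chloromagnesio)-3,5-bis(triisopropylsilyloxy)phenolate | CC(C)(C)OC(=O)N1CCCC[C@@H]1c1c(O[Si](C(C)C)(C(C)C)C(C)C)cc(O[Mg]Cl)c([Mg]Cl)c1O[Si](C(C)C)(C(C)C)C(C)C
A1 | alternative 1 | (R)-5,7-dimethoxy-6-(1-methylpiperidin-2-yl)-2-phenyl-4H-chromen-4-one | CN1CCCC[C@@H]1c1c(OC)cc2oc(-c3ccccc3)cc(=O)c2c1OC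
A2 | alternative 1 | 1-{6-bromo-2,4-dimethoxy-3-[(2R)-1-methylpiperidin-2-yl]phenyl}-3-phenylpropane-1,3-dione | CN1CCCC[C@@H]1c1c(OC)cc(Br)c(C(=O)CC(=O)c2ccccc2)c1OC
A3 | alternative 2 | (R)-2-[2,6-dimethoxy-4-(triisopropylsilyloxy)phenyl]-1-(4-methoxyphenyl)-2,3-dihydropyridin-4(1H)-one | COc1ccc(cc1)N1C=CC(=O)C[C@@H]1c1c(OC)cc(O[Si](C(C)C)(C(C)C)C(C)C)cc1OC
A4 | alternative 2 | (E)-1-[2,6-dimethoxy-4-(triisopropylsilyloxy)phenyl]-N-(4-methoxyphenyl)methanimine | COc1ccc(cc1)/N=C/c1c(OC)cc(O[Si](C(C)C)(C(C)C)C(C)C)cc1OC
A5 | alternative 2 | (E)-1-methoxy-3-(trimethylsilyloxy)buta-1,3-diene | CO/C=C/C(=C)O[Si](C)(C)C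
A6 | alternative 3 | (R)-2-[4-(benzyloxy)-2,6-dimethoxyphenyl]-1-methyl-1,2,3,6-tetrahydropyridine | CN1CC=CC[C@@H]1c1c(OC)cc(OCc2ccccc2)cc1OC
A7 | alternative 3 | (R)-N-allyl-1-[4-(benzyloxy)-2,6-dimethoxyphenyl]-N-methylbut-3-en-1-amine | C=CCN(C)[C@H](CC=C)c1c(OC)cc(OCc2ccccc2)cc1OC
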